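(All runs are calculated from invented constants, noise included.)

Take a small charge: in the west flask, 1.7 mM of free catalyst meets 0.76 M of substrate, so catalyst intermediate can hold at most 0.224% of the substrate. Follow one substrate molecule. It binds free catalyst, leaves as target, and may then turn into isomer of the product and back on free catalyst.

| flask | substrate | free catalyst | temperature | remark | time |
|---|---|---|---|---|---|
| west | 0.76 M | 1.7 mM | 70 °C | the very flask that is asked about, followed so far |  |
| south-west | 0.76 M | 3.4 mM | 65 °C | run made earlier |  |
| flask | 0.76 M | 1.7 mM | 70 °C |  | 15 h |

- west (time / min: target / %, substrate / %): 40.0: 57, 27; 60.0: 66, 17; 90.0: 60, 9; 150: 49, 0; 240: 40, 0; 360: 38, 0; 600: 39, 1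
- south-west (time / min: target / %, substrate / %): 1.50: 7, 96; 2.50: 11, 90; 4.00: 14, 85; 6.00: 26, 77; 8.00: 27, 70; 12.0: 40, 59; 20.0: 53, 43

(readings scatter by 2 percentage points)

- gamma: change nothing and wait 8.0 h more
- alpha: at 15 h raise the temperature by 15 K, then wait 8.0 h
- epsilon: at 15 h add free catalyst, 50.0% of the amount charged, then wait 8.0 h
- eta: at 15 h take out 90% of the target then present, then wait 8.0 h

- target that was removed still counts
- reactions considered so far: substrate + free catalyst <-> catalyst intermediate; catalyst intermediate -> free catalyst + target; target + free catalyst <-> isomer of the product + free catalyst
- additions bring no volume worth counting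

- target, in percent of the substrate first charged, at 15 h
- the option that brings most further target ("none" if no option brings more than 2 percentage points) (gamma / alpha / epsilon / eta / none)
- target present, with what was taken out counted in, in percent of the substrate first charged, after alpha
- target present, with what was taken out counted in, in percent of the substrate first charged, after eta

In the west run, substrate reads 0% at 240 min and 1% at 600 min, so the molecule then stands at its last fork. Count two amounts: target, P, the mean of the readings over those times, 39.0%, and isomer, E, the rest of the charge, setting aside the small share that catalyst intermediate can hold, 61.0%. Their ratio P/E is the odds ρ, the chance of finding a molecule as target against finding it as isomer once it has flipped both ways: 0.639.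

If the catalyst lives, this is thermodynamic control, not kinetic control. Free catalyst stands on both sides of the flip, so expect neither waiting nor more catalyst to move the odds, and expect about 39.0% at 15 h. The odds were read at 70 °C, so they tell nothing about alpha. Under eta, 35.1% leaves, and the rest shares out by the odds, returning 25.3% as target, for 60.4% in my reckoning.

The forecast gives 39% (37% to 41%), chooses eta, and puts alpha at 41% (35% to 47%). It puts eta at 59% (44% to 62%), below my figure, with the warning “If the catalyst is dead, the plateau is kinetic”.

The west flask gives 38.5%, and eta brings most, 21 percentage points, reaching 59.7%; alpha reaches 41.3%. Free catalyst there stands at 100% of its charge at 900 min. Use the odds on this result: taking out 90% of 38.5% removes 34.7%, and the odds return 25.5% from the rest.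

    substrate + free catalyst ⇌ catalyst intermediate (K = 0.630 /M, k = 0.320 /M/s, Ea = 52.0 kJ/mol, ΔH = −15.0 kJ/mol)
    catalyst intermediate → free catalyst + target (k = 10.0 /s, Ea = 74.0 kJ/mol)
    target + free catalyst ⇌ isomer of the product + free catalyst, rate k3*[free catalyst]*[target] forward; the back reaction follows from the equilibrium constant (K = 1.60, k = 0.0910 /M/s, Ea = 57.0 kJ/mol, ΔH = −8.00 kJ/mol)
    (constants at 70 °C)

Carry the odds to the neighbour with 1.9 M of substrate at the same temperature: they give 39.0% target. The computed flask holds 38.5% target and 61.5% isomer.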